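## The problem

The target (33) consists of two trans-2,3-diaryl-2,3-dihydrobenzofurans joined by one single bond, from C3 of dihydrobenzofuran 1 (O1, C2, C3, benzo ring A) to C5' of dihydrobenzofuran 2 (O1', C2', C3', benzo ring B). Ring A also carries an (E)-4-hydroxystyryl group at C4 and a phenol at C6; ring B carries a phenol at C7'; C3' bears a resorcinol ring (ring C); C2' and C2 each bear a 4-hydroxyphenyl ring. There are four stereocentres in two pairs, (2S,3S) and (2'R,3'R), and within a pair the trans arrangement is the stable one, so one centre can steer its neighbour. The pairs, however, are separated by ring B and the C3–C5' bond and have opposite absolute sense, so neither pair can set the other and absolute control must be supplied twice from outside. The C2–O1 and C2'–O1' bonds are benzylic ether bonds on carbons that carry a para-oxygenated aryl ring: acid ionises them, which opens the ring, epimerises C2 or C2', and, once the C4 stilbene is present, lets the alkene trap the C2 cation. Ring C is the most nucleophilic arene, so a late electrophilic halogenation cannot be directed to C5'; the seven phenols must stay masked through organometallic steps and be freed last. The feature that opens the route is that C3' and C2' (and likewise C3 and C2) are adjacent sp3 CH carbons, each carrying one aryl group besides the fused benzo ring, with the ring oxygen on C2' or C2; each carbon can therefore be inserted as a CHCl unit into a carbon–boron bond and then arylated, boron holding the place of the ring oxygen.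

## Retrosynthesis

**33 from 32 (seven O–CH3 bonds).** All phenols are carried as methyl ethers, because every aryl building block is then a catalogue compound and the ethers survive carbenoids, Grignard reagents, alkaline peroxide and CuI catalysis. The forward step is a BBr3 demethylation that must not ionise the two benzylic C–O bonds.

**32 from 30 and 31 (C4–vinyl bond).** Cutting here rather than at the alkene (Wittig) or at a C4 aldehyde fixes the E geometry in boronic acid 31. It also keeps the stilbene out of every organolithium, peroxide and CuI step. The C4 bromine of 30 costs nothing, as it is the second ortho-bromine of the ring A synthon. The forward Suzuki–Miyaura coupling has to tolerate one ortho substituent.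

**30 from 29, and 29 from 28 (C7a–O1, then C2–O from C2–B).** The ring is opened at the aryl–oxygen bond, not at C2–O1. Closure at C2–O1 would require a benzylic cation or a displacement at a crowded benzylic carbon. Closure at C7a–O1 is a CuI-catalysed O-arylation in which the carbinol C–O bond is never broken, so C2 is retained. Alcohol 29 comes from boronic ester 28 by stereoretentive oxidation.

**28 from 26, 7 and 12 (C2–C3 and C2–aryl).** C2 is inserted as a CHCl unit from dichloromethane (7) into the C3–B bond of 26 and arylated by Grignard reagent 12. The (S,S)-diol on boron decides C2.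

**26 from 20, 7 and 23 (C5'–C3 and C3–C3a); 23 from 21.** C3 is likewise a CHCl unit inserted into the C5'–B bond of aryl boronic ester 20. Ring A then arrives as the symmetrical 2,6-dibromo-4-methoxyphenyl magnesium reagent made from iodide 23, itself one Sandmeyer step from aniline 21. Placing the dihydrobenzofuran 2 aryl group on boron and ring A on magnesium, rather than the reverse, lets one diol enantiomer serve both cycles of this ring. The forward step must bring a doubly ortho-substituted nucleophile onto boron.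

**20 from 16 and 17 (C5'–B).** Bromine–lithium exchange, borylation and esterification with diol 17 turn the C5' bromine into the directing boronic ester. The bromine is carried from the first step because bromination of a finished dihydrobenzofuran 2 would attack ring C.

**16 from 15, and 15 from 14 (C7a'–O1', then C2'–O from C2'–B).** The same two operations as for dihydrobenzofuran 1, for the same reasons. The precursor 14 is acyclic, with both stereocentres in place.

**14 from 11, 7 and 12 (C3'–C2' and C2'–aryl; the key disconnection).** Both bonds to C2' are cut, leaving diarylmethyl boronic ester 11, dichloromethane 7 and the commercial Grignard reagent 12. No benzylic cation appears, and the new centre is set by the diol on boron.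

**11 from 6, 7 and 3; 6 from 4 and 5; 3 from 1.** C3' is again a CHCl unit, inserted into the aryl–boron bond of 6. Putting the 3,5-dimethoxyphenyl group on boron and the bromoaryl group of 3 on magnesium makes the (R,R)-diol give the required (R) centre, so no diol exchange is needed before the key step. Ester 6 is the condensation product of boronic acid 4 and diol 5. Arene 3 is made from 1 by C–H borylation at the only unhindered position followed by bromodeboronation.

## Roads not taken

Alternative 1: aryne insertion into a chiral stilbene oxide.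
- Cut: C7a–O1 and C3a–C3 of dihydrobenzofuran 1, so ring A comes from silyl aryl triflate A2, and C2 and C3 with their aryl groups from the enantioenriched trans-epoxide A3.
- Forward key step: CsF releases the 3-alkoxy-5-methoxybenzyne. The epoxide oxygen adds to the aryne carbon remote from the MOM ether (C7a), the benzylic C3–O bond ionises, and the aryl anion at C3a closes on C3 to give A1.
- Merits: one step assembles the whole dihydrofuran ring from two simple pieces, and chirality comes from a catalytic epoxidation with no stoichiometric director. In ring-forming steps this is clearly shorter than the four operations per ring used here.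
- Weak points: C3 passes through a benzylic zwitterion, so only C2 is transferred from A3 and C3 depends on trans collapse. A tosylate is needed to detune the C2 aryl ring so that the right C–O bond ionises. Insertion of arynes into epoxide C–O bonds rests on few examples. A1 carries ring B only as a guaiacyl ether with no handle at C3a', so dihydrobenzofuran 2, with two centres of opposite sense, would still have to be grown next to an acid-labile ring. MOM, benzyl and tosyl traffic and a triflate coupling for the styryl group would follow.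
- Comparison: the chosen plan is longer per ring, but it is cation-free, controls all four centres by reagent, and uses the same four operations for both rings.

Alternative 2: ring A grown by an intramolecular Danheiser benzannulation.
- Cut: C3a–C4, C3a–C7a, C6–C7 and C5–C6, so ring A is built de novo from the acyclic α-diazo dienone A5, which bears an ethynyl ether on the C2 oxygen.
- Forward key step: irradiation triggers a Wolff shift to a vinylketene, which adds [2+2] to the tethered ynol ether and closes the dihydrofuran. Warming gives 4π opening, 6π closure and tautomerisation to phenol A4.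
- Merits: ring A emerges with unambiguous substitution, a free and differentiated C6–OH, and the stilbene already in place. No cross-coupling on a hindered bromide is needed, and the bond count per step is higher than anything in the chosen route.
- Weak points: A5 is long to make, and its C2 and C3 centres must still be set acyclically beforehand, so the stereochemical problem is moved, not solved. A secondary benzylic ethynyl ether is prone to thermal retro-ene loss of ketene. The 4-methoxystilbene chromophore competes for light and can isomerise or dimerise. Ring B is again only a guaiacyl ether, leaving dihydrobenzofuran 2 unaddressed.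
- Comparison: against the regiochemical certainty of this road, the chosen plan sets a catalogue-derived 2,6-dibromoaryl ring A synthon that makes the substitution pattern trivial and needs no photochemistry.

Alternative 3: a dihydrocoumarin as temporary ring, contracted by anodic loss of CO2.
- Cut: O1'–C2' of dihydrobenzofuran 2. The precursor is lactone A7, which carries a C5' ester.
- Forward key step: one equivalent of Bu4NOH opens the lactone, and anodic (Hofer–Moest) oxidation of the arylacetate expels CO2. The resulting 4-methoxybenzylic cation at C2' is captured by the ring B phenol to give A6.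
- Merits: the C5' handle arrives with the ring, whereas the chosen route spends step 1 on it. A7 should be reachable by catalytic asymmetric conjugate arylation of a coumarin, and the contraction uses only current. For dihydrobenzofuran 2 alone this road is probably as short or shorter.
- Weak points: C2' is set by cation capture, so trans rests on substrate control. The anode must select the carboxylate in the presence of a phenol and two very electron-rich rings. The ester at C5' then has to become the C3 carbon of dihydrobenzofuran 1 by unrelated chemistry with its own source of absolute control.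
- Comparison: the chosen plan sets against this reagent control at both centres, no oxidation-potential question, and direct repetition of the sequence on the C5' boronic ester with the mirror-image diol.

Key step: step 4

Remark: the sense of induction is taken from the established behaviour of C2-symmetric 1,2-dialkylethanediol boronic esters, an (R,R)-diol giving the (S)-α-chloro boronic ester (Cl > C > B > H) and the (S,S)-diol its mirror image; 2,6-dibromo-4-methoxyaniline (21) is taken to be a catalogue compound.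

## Route

Step 1
Reactants: 1 2-bromo-1-iodo-3-methoxybenzene
Product: 3 2,5-dibromo-1-iodo-3-methoxybenzene, via aryl pinacol boronate 2 (not isolated)
Conditions: [Ir(OMe)(cod)]2 (cat.), 4,4'-di-tert-butyl-2,2'-bipyridine, B2pin2, THF, 80 °C; then CuBr2, MeOH/H2O, 80 °C
Reagents that add atoms: copper dibromide, Br[Cu]Br
Why: Arene C–H borylation with [Ir(OMe)(cod)]2 and the bipyridine ligand is governed by sterics and takes the only ring hydrogen of 1 without an ortho substituent (C5); bromodeboronation of 2 by CuBr2 in the same pot then places bromine there, and the aryl iodide and bromide are untouched by either stage.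

Step 2
Reactants: 4 (3,5-dimethoxyphenyl)boronic acid; 5 (1R,2R)-1,2-dicyclohexylethane-1,2-diol
Product: 6 (4R,5R)-4,5-dicyclohexyl-2-(3,5-dimethoxyphenyl)-1,3,2-dioxaborolane
Conditions: MgSO4, Et2O, 20 °C
Reagents that add atoms: none
Why: Condensation of a boronic acid with a 1,2-diol to the five-membered boronic ester, driven by removal of water; the C2-symmetric diol becomes the stereodirecting group of steps 3 and 4.

Step 3
Reactants: 6 (4R,5R)-4,5-dicyclohexyl-2-(3,5-dimethoxyphenyl)-1,3,2-dioxaborolane; 7 dichloromethane; 3 2,5-dibromo-1-iodo-3-methoxybenzene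
Product: 11 (4R,5R)-4,5-dicyclohexyl-2-[(R)-(2,5-dibromo-3-methoxyphenyl)(3,5-dimethoxyphenyl)methyl]-1,3,2-dioxaborolane, via (dichloromethyl)lithium 8 (not isolated), via (S)-chloro boronic ester 9 (not isolated), via arylmagnesium chloride 10 (not isolated)
Conditions: 7, n-BuLi, THF, −100 °C; then 6; ZnCl2, −100 → 20 °C; then 10 (from 3, iPrMgCl·LiCl, THF, −40 °C), −78 → 20 °C
Reagents that add atoms: none
Why: Matteson homologation and Grignard substitution: carbenoid 8 adds to boron, the aryl group shifts to carbon with ZnCl2 assistance while the (R,R)-diol selects the leaving chloride to give (S)-chloride 9, and the aryl group of 10 (made by iodine–magnesium exchange at −40 °C, where an ortho-bromoaryl Grignard reagent does not yet collapse to an aryne) shifts from boron to carbon with inversion to set C3' as (R). The dimethoxyphenyl group is put on boron and the bromoaryl group used as nucleophile because this order makes the (R,R)-diol deliver the required sense, and the meta-methoxy groups of 9 do not stabilise a benzylic cation.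

Step 4
Reactants: 11 (4R,5R)-4,5-dicyclohexyl-2-[(R)-(2,5-dibromo-3-methoxyphenyl)(3,5-dimethoxyphenyl)methyl]-1,3,2-dioxaborolane; 7 dichloromethane; 12 (4-methoxyphenyl)magnesium bromide
Product: 14 (4R,5R)-4,5-dicyclohexyl-2-[(1R,2R)-2-(2,5-dibromo-3-methoxyphenyl)-2-(3,5-dimethoxyphenyl)-1-(4-methoxyphenyl)ethyl]-1,3,2-dioxaborolane, via (1S,2R)-chloro boronic ester 13 (not isolated)
Conditions: 7, n-BuLi, THF, −100 °C (carbenoid 8 made again as in step 3); then 11; ZnCl2, −100 → 20 °C; then 12 (excess), −78 → 20 °C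
Reagents that add atoms: none
Why: This is a Matteson homologation followed by Grignard substitution, the closest known reaction type being LiCHCl2 insertion into chiral diol boronic esters with displacement of the α-chloride by an arylmagnesium halide. Carbenoid 8, made again from 7 and n-BuLi as in step 3, adds to boron of 11; on warming with ZnCl2 the diarylmethyl group shifts from boron to carbon with retention at C3' (forming C3'–C2'), while the (R,R)-diol decides which diastereotopic chloride leaves, so chloride 13 is (S) at C2'. Grignard reagent 12 then adds to boron and its aryl group shifts to C2' anti to the departing chloride (forming C2'–aryl), so C2' is inverted and ends (R), correctly placed for the later trans ring. No ring closes in this step. The one new stereocentre, C2', is thus set by the diol on boron and the inversion; C3' is only carried. The step needs selectivity for boron over the two aryl bromides and over the acidic benzhydryl C–H of 11: the carbenoid is preformed at −100 °C so that no butyllithium remains, and complexation at boron is faster than deprotonation. The chloride-bearing carbon of 13 is not benzylic, which together with ZnCl2 keeps it from epimerising by chloride exchange before the aryl shift; 12 is used in excess over ZnCl2.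

Step 5
Reactants: 14 (4R,5R)-4,5-dicyclohexyl-2-[(1R,2R)-2-(2,5-dibromo-3-methoxyphenyl)-2-(3,5-dimethoxyphenyl)-1-(4-methoxyphenyl)ethyl]-1,3,2-dioxaborolane
Product: 15 (1R,2R)-2-(2,5-dibromo-3-methoxyphenyl)-2-(3,5-dimethoxyphenyl)-1-(4-methoxyphenyl)ethan-1-ol
Conditions: H2O2 (30% aq.), NaOH, THF/H2O, 0 → 20 °C
Reagents that add atoms: hydrogen peroxide, OO
Why: Oxidation of a boronic ester with alkaline hydrogen peroxide: hydroperoxide adds to boron and C2' shifts from boron to oxygen with retention, so the (1R) alcohol results and diol 5 is recovered.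

Step 6
Reactants: 15 (1R,2R)-2-(2,5-dibromo-3-methoxyphenyl)-2-(3,5-dimethoxyphenyl)-1-(4-methoxyphenyl)ethan-1-ol
Product: 16 (2R,3R)-5-bromo-3-(3,5-dimethoxyphenyl)-7-methoxy-2-(4-methoxyphenyl)-2,3-dihydro-1-benzofuran
Conditions: CuI (cat.), 3,4,7,8-tetramethyl-1,10-phenanthroline, Cs2CO3, toluene, 110 °C
Reagents that add atoms: none
Why: Ullmann-type intramolecular O-arylation catalysed by CuI (5-exo closure of the alkoxide onto the ortho C–Br bond); the carbinol C–O bond is never broken, so C2' is retained, and the C5 bromine cannot reach the alkoxide and remains as the handle for dihydrobenzofuran 1.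

Step 7
Reactants: 16 (2R,3R)-5-bromo-3-(3,5-dimethoxyphenyl)-7-methoxy-2-(4-methoxyphenyl)-2,3-dihydro-1-benzofuran; 17 (1S,2S)-1,2-dicyclohexylethane-1,2-diol
Product: 20 (4S,5S)-4,5-dicyclohexyl-2-[(2R,3R)-3-(3,5-dimethoxyphenyl)-7-methoxy-2-(4-methoxyphenyl)-2,3-dihydro-1-benzofuran-5-yl]-1,3,2-dioxaborolane, via aryllithium 18 (not isolated), via arylboronic acid 19 (not isolated)
Conditions: n-BuLi, THF, −78 °C; B(OMe)3, −78 → 20 °C; 1 M aq. HCl, 0 °C; then 17, MgSO4, Et2O, 20 °C
Reagents that add atoms: trimethyl borate, COB(OC)OC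
Why: Bromine–lithium exchange at −78 °C is faster than deprotonation of the benzylic ring hydrogens; aryllithium 18 is trapped by B(OMe)3 and boronic acid 19 is condensed with the antipodal diol 17, which will direct the two homologations of dihydrobenzofuran 1.

Step 8
Reactants: 21 2,6-dibromo-4-methoxyaniline
Product: 23 1,3-dibromo-2-iodo-5-methoxybenzene, via arenediazonium hydrogensulfate 22 (not isolated)
Conditions: NaNO2, H2SO4, AcOH, 0–10 °C; then KI, H2O, 0 → 60 °C
Reagents that add atoms: potassium iodide, [K+].[I-]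
Why: Sandmeyer-type iodination: diazotisation of the weakly basic 2,6-dibromoaniline in sulfuric/acetic acid and displacement of N2 by iodide, which proceeds without a catalyst.

Step 9
Reactants: 20 (4S,5S)-4,5-dicyclohexyl-2-[(2R,3R)-3-(3,5-dimethoxyphenyl)-7-methoxy-2-(4-methoxyphenyl)-2,3-dihydro-1-benzofuran-5-yl]-1,3,2-dioxaborolane; 7 dichloromethane; 23 1,3-dibromo-2-iodo-5-methoxybenzene
Product: 26 (4S,5S)-4,5-dicyclohexyl-2-[(S)-(2,6-dibromo-4-methoxyphenyl)[(2R,3R)-3-(3,5-dimethoxyphenyl)-7-methoxy-2-(4-methoxyphenyl)-2,3-dihydro-1-benzofuran-5-yl]methyl]-1,3,2-dioxaborolane, via (R)-chloro boronic ester 24 (not isolated), via arylmagnesium chloride 25 (not isolated)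
Conditions: 7, n-BuLi, THF, −100 °C (carbenoid 8 made again as in step 3); then 20; ZnCl2, −100 → 0 °C; then 25 (from 23, iPrMgCl·LiCl, THF, −40 °C), −78 → 20 °C
Reagents that add atoms: none
Why: The Matteson sequence of step 3 with the antipodal diol: carbenoid 8, made again from 7, adds to boron of 20, the C5' aryl group shifts from boron to the carbenoid carbon to give (R)-chloride 24 (forming C5'–C3), and the aryl group of 25 shifts with inversion to set C3 as (S) (forming C3–C3a). Reagent 25 is made by iodine–magnesium exchange at −40 °C and added cold; its two ortho-bromines later serve the ring closure and the styryl coupling, and the para-alkoxybenzylic chloride 24 is generated and consumed in one flask without warming above 0 °C.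

Step 10
Reactants: 26 (4S,5S)-4,5-dicyclohexyl-2-[(S)-(2,6-dibromo-4-methoxyphenyl)[(2R,3R)-3-(3,5-dimethoxyphenyl)-7-methoxy-2-(4-methoxyphenyl)-2,3-dihydro-1-benzofuran-5-yl]methyl]-1,3,2-dioxaborolane; 7 dichloromethane; 12 (4-methoxyphenyl)magnesium bromide
Product: 28 (4S,5S)-4,5-dicyclohexyl-2-[(1S,2S)-2-(2,6-dibromo-4-methoxyphenyl)-2-[(2R,3R)-3-(3,5-dimethoxyphenyl)-7-methoxy-2-(4-methoxyphenyl)-2,3-dihydro-1-benzofuran-5-yl]-1-(4-methoxyphenyl)ethyl]-1,3,2-dioxaborolane, via (1R,2S)-chloro boronic ester 27 (not isolated)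
Conditions: 7, n-BuLi, THF, −100 °C (carbenoid 8 made again as in step 3); then 26; ZnCl2, −100 → 20 °C; then 12 (excess), −78 → 20 °C
Reagents that add atoms: none
Why: Repeat of the key step in the mirror-image series: carbenoid 8, made again from 7, adds to boron of 26, the (S,S)-diol makes 27 the (1R)-chloride, the crowded diarylmethyl group shifts with retention at C3, and the anisyl group of 12 shifts with inversion to give (1S)-28, the precursor of the trans ring.

Step 11
Reactants: 28 (4S,5S)-4,5-dicyclohexyl-2-[(1S,2S)-2-(2,6-dibromo-4-methoxyphenyl)-2-[(2R,3R)-3-(3,5-dimethoxyphenyl)-7-methoxy-2-(4-methoxyphenyl)-2,3-dihydro-1-benzofuran-5-yl]-1-(4-methoxyphenyl)ethyl]-1,3,2-dioxaborolane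
Product: 29 (1S,2S)-2-(2,6-dibromo-4-methoxyphenyl)-2-[(2R,3R)-3-(3,5-dimethoxyphenyl)-7-methoxy-2-(4-methoxyphenyl)-2,3-dihydro-1-benzofuran-5-yl]-1-(4-methoxyphenyl)ethan-1-ol
Conditions: H2O2 (30% aq.), NaOH, THF/H2O, 0 → 20 °C
Reagents that add atoms: hydrogen peroxide, OO
Why: Stereoretentive oxidation of the C–B bond by alkaline hydrogen peroxide, as in step 5; diol 17 is recovered.

Step 12
Reactants: 29 (1S,2S)-2-(2,6-dibromo-4-methoxyphenyl)-2-[(2R,3R)-3-(3,5-dimethoxyphenyl)-7-methoxy-2-(4-methoxyphenyl)-2,3-dihydro-1-benzofuran-5-yl]-1-(4-methoxyphenyl)ethan-1-ol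
Product: 30 (2S,3S)-4-bromo-3-[(2R,3R)-3-(3,5-dimethoxyphenyl)-7-methoxy-2-(4-methoxyphenyl)-2,3-dihydro-1-benzofuran-5-yl]-6-methoxy-2-(4-methoxyphenyl)-2,3-dihydro-1-benzofuran
Conditions: CuI (cat.), 3,4,7,8-tetramethyl-1,10-phenanthroline, Cs2CO3, toluene, 110 °C
Reagents that add atoms: none
Why: Ullmann-type intramolecular O-arylation catalysed by CuI as in step 6, with retention at C2; the two ortho-bromines are interchanged by rotation about the C3–aryl bond, so either closes to the same product and the other is left at C4.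

Step 13
Reactants: 30 (2S,3S)-4-bromo-3-[(2R,3R)-3-(3,5-dimethoxyphenyl)-7-methoxy-2-(4-methoxyphenyl)-2,3-dihydro-1-benzofuran-5-yl]-6-methoxy-2-(4-methoxyphenyl)-2,3-dihydro-1-benzofuran; 31 [(E)-2-(4-methoxyphenyl)ethenyl]boronic acid
Product: 32 (2S,3S)-3-[(2R,3R)-3-(3,5-dimethoxyphenyl)-7-methoxy-2-(4-methoxyphenyl)-2,3-dihydro-1-benzofuran-5-yl]-6-methoxy-2-(4-methoxyphenyl)-4-[(E)-2-(4-methoxyphenyl)ethenyl]-2,3-dihydro-1-benzofuran
Conditions: Pd(OAc)2 (cat.), SPhos, K3PO4, toluene/H2O, 90 °C
Reagents that add atoms: none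
Why: Suzuki–Miyaura coupling; the E geometry is carried in 31 and retained through transmetalation and reductive elimination, and a bulky dialkylbiarylphosphine copes with the ortho-substituted bromide. The stilbene thus appears only after all organolithium, peroxide and CuI steps.

Step 14
Reactants: 32 (2S,3S)-3-[(2R,3R)-3-(3,5-dimethoxyphenyl)-7-methoxy-2-(4-methoxyphenyl)-2,3-dihydro-1-benzofuran-5-yl]-6-methoxy-2-(4-methoxyphenyl)-4-[(E)-2-(4-methoxyphenyl)ethenyl]-2,3-dihydro-1-benzofuran
Product: 33 5-[(2R,3R)-7-hydroxy-5-[(2S,3S)-6-hydroxy-2-(4-hydroxyphenyl)-4-[(E)-2-(4-hydroxyphenyl)ethenyl]-2,3-dihydro-1-benzofuran-3-yl]-2-(4-hydroxyphenyl)-2,3-dihydro-1-benzofuran-3-yl]benzene-1,3-diol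
Conditions: BBr3, CH2Cl2, −78 → 0 °C; then MeOH/H2O
Reagents that add atoms: none
Why: Lewis acid cleavage of aryl methyl ethers by BBr3 (bromide attacks the methyl group of the aryl–oxygen–boron adduct), started at −78 °C and stopped at 0 °C to keep the C2–O1 and C2'–O1' bonds from ionising; aqueous work-up frees the seven phenols.

## Compound list

1 | 2-bromo-1-iodo-3-methoxybenzene | COc1cccc(I)c1Br | starting material
2 | 2-(4-bromo-3-iodo-5-methoxyphenyl)-4,4,5,5-tetramethyl-1,3,2-dioxaborolane | COc1cc(B2OC(C)(C)C(C)(C)O2)cc(I)c1Br | intermediate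
3 | 2,5-dibromo-1-iodo-3-methoxybenzene | COc1cc(Br)cc(I)c1Br | intermediate
4 | (3,5-dimethoxyphenyl)boronic acid | COc1cc(OC)cc(B(O)O)c1 | starting material
5 | (1R,2R)-1,2-dicyclohexylethane-1,2-diol | O[C@H](C1CCCCC1)[C@H](O)C1CCCCC1 | starting material
6 | (4R,5R)-4,5-dicyclohexyl-2-(3,5-dimethoxyphenyl)-1,3,2-dioxaborolane | COc1cc(OC)cc(c1)B1O[C@H](C2CCCCC2)[C@@H](C2CCCCC2)O1 | intermediate
7 | dichloromethane | ClCCl | starting material
8 | (dichloromethyl)lithium | [Li]C(Cl)Cl | intermediate
9 | (4R,5R)-2-[(S)-chloro(3,5-dimethoxyphenyl)methyl]-4,5-dicyclohexyl-1,3,2-dioxaborolane | COc1cc(OC)cc(c1)[C@@H](Cl)B1O[C@H](C2CCCCC2)[C@@H](C2CCCCC2)O1 | intermediate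
10 | (2,5-dibromo-3-methoxyphenyl)magnesium chloride | COc1cc(Br)cc([Mg]Cl)c1Br | intermediate
11 | (4R,5R)-4,5-dicyclohexyl-2-[(R)-(2,5-dibromo-3-methoxyphenyl)(3,5-dimethoxyphenyl)methyl]-1,3,2-dioxaborolane | COc1cc(Br)cc([C@@H](c2cc(OC)cc(OC)c2)B2O[C@H](C3CCCCC3)[C@@H](C3CCCCC3)O2)c1Br | intermediate
12 | (4-methoxyphenyl)magnesium bromide | COc1ccc([Mg]Br)cc1 | starting material
13 | (4R,5R)-2-[(1S,2R)-1-chloro-2-(2,5-dibromo-3-methoxyphenyl)-2-(3,5-dimethoxyphenyl)ethyl]-4,5-dicyclohexyl-1,3,2-dioxaborolane | COc1cc(Br)cc([C@@H](c2cc(OC)cc(OC)c2)[C@@H](Cl)B2O[C@H](C3CCCCC3)[C@@H](C3CCCCC3)O2)c1Br | intermediate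
14 | (4R,5R)-4,5-dicyclohexyl-2-[(1R,2R)-2-(2,5-dibromo-3-methoxyphenyl)-2-(3,5-dimethoxyphenyl)-1-(4-methoxyphenyl)ethyl]-1,3,2-dioxaborolane | COc1cc(Br)cc([C@@H](c2cc(OC)cc(OC)c2)[C@H](c2ccc(OC)cc2)B2O[C@H](C3CCCCC3)[C@@H](C3CCCCC3)O2)c1Br | intermediate
15 | (1R,2R)-2-(2,5-dibromo-3-methoxyphenyl)-2-(3,5-dimethoxyphenyl)-1-(4-methoxyphenyl)ethan-1-ol | COc1cc(Br)cc([C@@H](c2cc(OC)cc(OC)c2)[C@H](c2ccc(OC)cc2)O)c1Br | intermediate
16 | (2R,3R)-5-bromo-3-(3,5-dimethoxyphenyl)-7-methoxy-2-(4-methoxyphenyl)-2,3-dihydro-1-benzofuran | Brc1cc(OC)c2c(c1)[C@@H](c1cc(OC)cc(OC)c1)[C@H](c1ccc(OC)cc1)O2 | intermediate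
17 | (1S,2S)-1,2-dicyclohexylethane-1,2-diol | O[C@@H](C1CCCCC1)[C@@H](O)C1CCCCC1 | starting material
18 | [(2R,3R)-3-(3,5-dimethoxyphenyl)-7-methoxy-2-(4-methoxyphenyl)-2,3-dihydro-1-benzofuran-5-yl]lithium | [Li]c1cc(OC)c2c(c1)[C@@H](c1cc(OC)cc(OC)c1)[C@H](c1ccc(OC)cc1)O2 | intermediate
19 | [(2R,3R)-3-(3,5-dimethoxyphenyl)-7-methoxy-2-(4-methoxyphenyl)-2,3-dihydro-1-benzofuran-5-yl]boronic acid | OB(O)c1cc(OC)c2c(c1)[C@@H](c1cc(OC)cc(OC)c1)[C@H](c1ccc(OC)cc1)O2 | intermediate
20 | (4S,5S)-4,5-dicyclohexyl-2-[(2R,3R)-3-(3,5-dimethoxyphenyl)-7-methoxy-2-(4-methoxyphenyl)-2,3-dihydro-1-benzofuran-5-yl]-1,3,2-dioxaborolane | B1(O[C@@H](C2CCCCC2)[C@H](C2CCCCC2)O1)c1cc(OC)c2c(c1)[C@@H](c1cc(OC)cc(OC)c1)[C@H](c1ccc(OC)cc1)O2 | intermediate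
21 | 2,6-dibromo-4-methoxyaniline | COc1cc(Br)c(N)c(Br)c1 | starting material
22 | 2,6-dibromo-4-methoxybenzenediazonium hydrogensulfate | COc1cc(Br)c([N+]#N)c(Br)c1.OS(=O)(=O)[O-] | intermediate
23 | 1,3-dibromo-2-iodo-5-methoxybenzene | COc1cc(Br)c(I)c(Br)c1 | intermediate
24 | (4S,5S)-2-[(R)-chloro[(2R,3R)-3-(3,5-dimethoxyphenyl)-7-methoxy-2-(4-methoxyphenyl)-2,3-dihydro-1-benzofuran-5-yl]methyl]-4,5-dicyclohexyl-1,3,2-dioxaborolane | Cl[C@@H](c1cc(OC)c2c(c1)[C@@H](c1cc(OC)cc(OC)c1)[C@H](c1ccc(OC)cc1)O2)B1O[C@@H](C2CCCCC2)[C@H](C2CCCCC2)O1 | intermediate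
25 | (2,6-dibromo-4-methoxyphenyl)magnesium chloride | COc1cc(Br)c([Mg]Cl)c(Br)c1 | intermediate
26 | (4S,5S)-4,5-dicyclohexyl-2-[(S)-(2,6-dibromo-4-methoxyphenyl)[(2R,3R)-3-(3,5-dimethoxyphenyl)-7-methoxy-2-(4-methoxyphenyl)-2,3-dihydro-1-benzofuran-5-yl]methyl]-1,3,2-dioxaborolane | COc1cc(Br)c(c(Br)c1)[C@H](c1cc(OC)c2c(c1)[C@@H](c1cc(OC)cc(OC)c1)[C@H](c1ccc(OC)cc1)O2)B1O[C@@H](C2CCCCC2)[C@H](C2CCCCC2)O1 | intermediate
27 | (4S,5S)-2-[(1R,2S)-1-chloro-2-(2,6-dibromo-4-methoxyphenyl)-2-[(2R,3R)-3-(3,5-dimethoxyphenyl)-7-methoxy-2-(4-methoxyphenyl)-2,3-dihydro-1-benzofuran-5-yl]ethyl]-4,5-dicyclohexyl-1,3,2-dioxaborolane | COc1cc(Br)c(c(Br)c1)[C@H](c1cc(OC)c2c(c1)[C@@H](c1cc(OC)cc(OC)c1)[C@H](c1ccc(OC)cc1)O2)[C@H](Cl)B1O[C@@H](C2CCCCC2)[C@H](C2CCCCC2)O1 | intermediate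
28 | (4S,5S)-4,5-dicyclohexyl-2-[(1S,2S)-2-(2,6-dibromo-4-methoxyphenyl)-2-[(2R,3R)-3-(3,5-dimethoxyphenyl)-7-methoxy-2-(4-methoxyphenyl)-2,3-dihydro-1-benzofuran-5-yl]-1-(4-methoxyphenyl)ethyl]-1,3,2-dioxaborolane | COc1cc(Br)c(c(Br)c1)[C@H](c1cc(OC)c2c(c1)[C@@H](c1cc(OC)cc(OC)c1)[C@H](c1ccc(OC)cc1)O2)[C@@H](c1ccc(OC)cc1)B1O[C@@H](C2CCCCC2)[C@H](C2CCCCC2)O1 | intermediate
29 | (1S,2S)-2-(2,6-dibromo-4-methoxyphenyl)-2-[(2R,3R)-3-(3,5-dimethoxyphenyl)-7-methoxy-2-(4-methoxyphenyl)-2,3-dihydro-1-benzofuran-5-yl]-1-(4-methoxyphenyl)ethan-1-ol | COc1cc(Br)c(c(Br)c1)[C@H](c1cc(OC)c2c(c1)[C@@H](c1cc(OC)cc(OC)c1)[C@H](c1ccc(OC)cc1)O2)[C@@H](c1ccc(OC)cc1)O | intermediate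
30 | (2S,3S)-4-bromo-3-[(2R,3R)-3-(3,5-dimethoxyphenyl)-7-methoxy-2-(4-methoxyphenyl)-2,3-dihydro-1-benzofuran-5-yl]-6-methoxy-2-(4-methoxyphenyl)-2,3-dihydro-1-benzofuran | Brc1cc(OC)cc2c1[C@H](c1cc(OC)c3c(c1)[C@@H](c1cc(OC)cc(OC)c1)[C@H](c1ccc(OC)cc1)O3)[C@@H](c1ccc(OC)cc1)O2 | intermediate
31 | [(E)-2-(4-methoxyphenyl)ethenyl]boronic acid | COc1ccc(/C=C/B(O)O)cc1 | starting material
32 | (2S,3S)-3-[(2R,3R)-3-(3,5-dimethoxyphenyl)-7-methoxy-2-(4-methoxyphenyl)-2,3-dihydro-1-benzofuran-5-yl]-6-methoxy-2-(4-methoxyphenyl)-4-[(E)-2-(4-methoxyphenyl)ethenyl]-2,3-dihydro-1-benzofuran | COc1ccc(/C=C/c2cc(OC)cc3c2[C@H](c2cc(OC)c4c(c2)[C@@H](c2cc(OC)cc(OC)c2)[C@H](c2ccc(OC)cc2)O4)[C@@H](c2ccc(OC)cc2)O3)cc1 | intermediate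
33 | 5-[(2R,3R)-7-hydroxy-5-[(2S,3S)-6-hydroxy-2-(4-hydroxyphenyl)-4-[(E)-2-(4-hydroxyphenyl)ethenyl]-2,3-dihydro-1-benzofuran-3-yl]-2-(4-hydroxyphenyl)-2,3-dihydro-1-benzofuran-3-yl]benzene-1,3-diol | Oc1ccc(/C=C/c2cc(O)cc3c2[C@H](c2cc(O)c4c(c2)[C@@H](c2cc(O)cc(O)c2)[C@H](c2ccc(O)cc2)O4)[C@@H](c2ccc(O)cc2)O3)cc1 | target

## Step count and least certain steps

Total step count: 14. Longest linear sequence: 12 steps (from 4 through steps 2–7 and 9–14; the branch from 1 is equally long).

**Step 4 (key step).** The most likely failure is erosion of diol control at C2'. The borate from crowded 11 rearranges slowly, so chloride exchange at 13, or a sluggish aryl shift beside the triaryl-substituted C3', can leak the C2' epimer.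
Fallback (sets out from 11, rejoins at 16): control at C2' is handed from the reagent to thermodynamics. The homologation is run as before, and the epimeric (1S,2R)-boronic ester F1 is oxidised with alkaline H2O2 to the (1S,2R)-alcohol F2. CuI/Cs2CO3 closes this to the cis-dihydrobenzofuran F3. Brief treatment with CF3CO2H in CH2Cl2 at 0 °C opens the C2'–O1' bond to the 4-methoxybenzylic cation, which recloses anti to the C3' aryl group to give trans 16. C3' is not expected to be touched by acid; loss of its proton from the open cation would be the thing to watch.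

**Step 9.** Three processes threaten it. The doubly ortho-substituted nucleophile 25 may add to boron too slowly and lose MgBrCl to an aryne on warming. The electron-poor 2,6-dibromoaryl group may shift slowly. The para-alkoxybenzylic chloride 24 may ionise or exchange chloride, eroding C3.
Fallback (sets out from 16 and 23, rejoins at 26): the roles of the two aryl groups are reversed. Iodide 23 is converted (iPrMgCl·LiCl, B(OMe)3, then diol 5) into the (R,R)-diol ester of (2,6-dibromo-4-methoxyphenyl)boronic acid F4. LiCHCl2/ZnCl2 homologates this to the (S)-chloride F5, whose two ortho-bromines hold the ring out of conjugation and so protect the benzylic chloride. After removal of ZnCl2, the unhindered aryllithium 18 (from 16 as in step 7) adds to boron at −78 °C and shifts with inversion, giving the (S)-diarylmethyl boronic ester of the (R,R)-diol F6. The second cycle needs the antipodal diol, so F6 is cleaved with KHF2 to the potassium trifluoroborate F7 and re-esterified with diol 17 (Me3SiCl, MeCN/H2O) to give 26.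

**Step 14.** The Lewis acid may ionise the C2–O1 bond and the C4 styrene may capture the benzylic cation in an irreversible cyclisation; ring-opening and epimerisation at C2 or C2' are further risks.
Fallback (sets out from 30, rejoins at 33): the ethers are cleaved before the alkene exists, so ring-opening can only reverse to the trans ring. BBr3 on 30 gives the hexaphenol bromide F8, and Ac2O/pyridine gives the hexaacetate F9. A Heck reaction with 4-acetoxystyrene (Pd(OAc)2, P(o-tol)3, Et3N, DMF, 100 °C) gives the heptaacetate F10. K2CO3 in MeOH at 0 °C then removes the acetates under non-acidic conditions to give 33.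

**Step 3.** The ortho-bromoaryl Grignard reagent 10 may form an aryne if borate formation is slow, and the benzylic chloride 9 may partly epimerise while it waits.
Fallback (sets out from 3, rejoins at 11): the aryl roles are reversed and the diol is exchanged afterwards. Iodide 3 is converted (iPrMgCl·LiCl, B(OMe)3, then diol 17) into the (S,S)-diol ester of (2,5-dibromo-3-methoxyphenyl)boronic acid F11. LiCHCl2/ZnCl2 gives the (R)-chloride F12. Commercial 3,5-dimethoxyphenylmagnesium bromide, which has no ortho halogen and is stable at room temperature, displaces chloride with inversion to give the (R)-diarylmethyl boronic ester of the (S,S)-diol F13. KHF2 gives the potassium trifluoroborate F14, and Me3SiCl with diol 5 gives 11.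

## Further compounds

F1 | step 4 | (4R,5R)-4,5-dicyclohexyl-2-[(1S,2R)-2-(2,5-dibromo-3-methoxyphenyl)-2-(3,5-dimethoxyphenyl)-1-(4-methoxyphenyl)ethyl]-1,3,2-dioxaborolane | COc1cc(Br)cc([C@@H](c2cc(OC)cc(OC)c2)[C@@H](c2ccc(OC)cc2)B2O[C@H](C3CCCCC3)[C@@H](C3CCCCC3)O2)c1Br
F2 | step 4 | (1S,2R)-2-(2,5-dibromo-3-methoxyphenyl)-2-(3,5-dimethoxyphenyl)-1-(4-methoxyphenyl)ethan-1-ol | COc1cc(Br)cc([C@@H](c2cc(OC)cc(OC)c2)[C@@H](c2ccc(OC)cc2)O)c1Br
F3 | step 4 | (2S,3R)-5-bromo-3-(3,5-dimethoxyphenyl)-7-methoxy-2-(4-methoxyphenyl)-2,3-dihydro-1-benzofuran (cis) | Brc1cc(OC)c2c(c1)[C@@H](c1cc(OC)cc(OC)c1)[C@@H](c1ccc(OC)cc1)O2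
F4 | step 9 | (4R,5R)-4,5-dicyclohexyl-2-(2,6-dibromo-4-methoxyphenyl)-1,3,2-dioxaborolane | COc1cc(Br)c(B2O[C@H](C3CCCCC3)[C@@H](C3CCCCC3)O2)c(Br)c1
F5 | step 9 | (4R,5R)-2-[(S)-chloro(2,6-dibromo-4-methoxyphenyl)methyl]-4,5-dicyclohexyl-1,3,2-dioxaborolane | COc1cc(Br)c(c(Br)c1)[C@@H](Cl)B1O[C@H](C2CCCCC2)[C@@H](C2CCCCC2)O1
F6 | step 9 | (4R,5R)-4,5-dicyclohexyl-2-[(S)-(2,6-dibromo-4-methoxyphenyl)[(2R,3R)-3-(3,5-dimethoxyphenyl)-7-methoxy-2-(4-methoxyphenyl)-2,3-dihydro-1-benzofuran-5-yl]methyl]-1,3,2-dioxaborolane | COc1cc(Br)c(c(Br)c1)[C@H](c1cc(OC)c2c(c1)[C@@H](c1cc(OC)cc(OC)c1)[C@H](c1ccc(OC)cc1)O2)B1O[C@H](C2CCCCC2)[C@@H](C2CCCCC2)O1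
F7 | step 9 | potassium [(S)-(2,6-dibromo-4-methoxyphenyl)[(2R,3R)-3-(3,5-dimethoxyphenyl)-7-methoxy-2-(4-methoxyphenyl)-2,3-dihydro-1-benzofuran-5-yl]methyl]trifluoroborate | COc1cc(Br)c(c(Br)c1)[C@H](c1cc(OC)c2c(c1)[C@@H](c1cc(OC)cc(OC)c1)[C@H](c1ccc(OC)cc1)O2)[B-](F)(F)F.[K+]
F8 | step 14 | (2S,3S)-4-bromo-3-[(2R,3R)-3-(3,5-dihydroxyphenyl)-7-hydroxy-2-(4-hydroxyphenyl)-2,3-dihydro-1-benzofuran-5-yl]-2-(4-hydroxyphenyl)-2,3-dihydro-1-benzofuran-6-ol | Brc1cc(O)cc2c1[C@H](c1cc(O)c3c(c1)[C@@H](c1cc(O)cc(O)c1)[C@H](c1ccc(O)cc1)O3)[C@@H](c1ccc(O)cc1)O2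
F9 | step 14 | hexaacetate of F8 (all six phenols as acetates) | Brc1cc(OC(C)=O)cc2c1[C@H](c1cc(OC(C)=O)c3c(c1)[C@@H](c1cc(OC(C)=O)cc(OC(C)=O)c1)[C@H](c1ccc(OC(C)=O)cc1)O3)[C@@H](c1ccc(OC(C)=O)cc1)O2
F10 | step 14 | heptaacetate of 33 (all seven phenols as acetates) | CC(=O)Oc1ccc(/C=C/c2cc(OC(C)=O)cc3c2[C@H](c2cc(OC(C)=O)c4c(c2)[C@@H](c2cc(OC(C)=O)cc(OC(C)=O)c2)[C@H](c2ccc(OC(C)=O)cc2)O4)[C@@H](c2ccc(OC(C)=O)cc2)O3)cc1
F11 | step 3 | (4S,5S)-4,5-dicyclohexyl-2-(2,5-dibromo-3-methoxyphenyl)-1,3,2-dioxaborolane | COc1cc(Br)cc(B2O[C@@H](C3CCCCC3)[C@H](C3CCCCC3)O2)c1Br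
F12 | step 3 | (4S,5S)-2-[(R)-chloro(2,5-dibromo-3-methoxyphenyl)methyl]-4,5-dicyclohexyl-1,3,2-dioxaborolane | COc1cc(Br)cc([C@H](Cl)B2O[C@@H](C3CCCCC3)[C@H](C3CCCCC3)O2)c1Br
F13 | step 3 | (4S,5S)-4,5-dicyclohexyl-2-[(R)-(2,5-dibromo-3-methoxyphenyl)(3,5-dimethoxyphenyl)methyl]-1,3,2-dioxaborolane | COc1cc(Br)cc([C@@H](c2cc(OC)cc(OC)c2)B2O[C@@H](C3CCCCC3)[C@H](C3CCCCC3)O2)c1Br
F14 | step 3 | potassium [(R)-(2,5-dibromo-3-methoxyphenyl)(3,5-dimethoxyphenyl)methyl]trifluoroborate | COc1cc(Br)cc([C@@H](c2cc(OC)cc(OC)c2)[B-](F)(F)F)c1Br.[K+]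
A1 | alternative 1 | 4-[(2S,3S)-3-[4-(benzyloxy)-3-methoxyphenyl]-6-methoxy-4-(methoxymethoxy)-2,3-dihydro-1-benzofuran-2-yl]phenyl 4-methylbenzenesulfonate | COCOc1cc(OC)cc2c1[C@H](c1cc(OC)c(OCc3ccccc3)cc1)[C@@H](c1ccc(OS(=O)(=O)c3ccc(C)cc3)cc1)O2
A2 | alternative 1 | 5-methoxy-3-(methoxymethoxy)-2-(trimethylsilyl)phenyl trifluoromethanesulfonate | COCOc1cc(OC)cc(OS(=O)(=O)C(F)(F)F)c1[Si](C)(C)C
A3 | alternative 1 | 4-[(2R,3R)-3-[4-(benzyloxy)-3-methoxyphenyl]oxiran-2-yl]phenyl 4-methylbenzenesulfonate | COc1cc(ccc1OCc1ccccc1)[C@@H]1[C@@H](c2ccc(OS(=O)(=O)c3ccc(C)cc3)cc2)O1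
A4 | alternative 2 | (2S,3S)-3-[4-(benzyloxy)-3-methoxyphenyl]-2-(4-methoxyphenyl)-4-[(E)-2-(4-methoxyphenyl)ethenyl]-2,3-dihydro-1-benzofuran-6-ol | COc1ccc(/C=C/c2cc(O)cc3c2[C@H](c2cc(OC)c(OCc4ccccc4)cc2)[C@@H](c2ccc(OC)cc2)O3)cc1
A5 | alternative 2 | (1E,6S,7S)-6-[4-(benzyloxy)-3-methoxyphenyl]-5-diazo-7-(ethynyloxy)-1,7-bis(4-methoxyphenyl)-3-methylidenehept-1-en-4-one | C=C(/C=C/c1ccc(OC)cc1)C(=O)C(=[N+]=[N-])[C@H](c1cc(OC)c(OCc2ccccc2)cc1)[C@@H](c1ccc(OC)cc1)OC#C
A6 | alternative 3 | methyl (2R,3R)-3-(3,5-dimethoxyphenyl)-7-methoxy-2-(4-methoxyphenyl)-2,3-dihydro-1-benzofuran-5-carboxylate | COC(=O)c1cc(OC)c2c(c1)[C@@H](c1cc(OC)cc(OC)c1)[C@H](c1ccc(OC)cc1)O2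
A7 | alternative 3 | methyl (3R,4R)-4-(3,5-dimethoxyphenyl)-8-methoxy-3-(4-methoxyphenyl)-2-oxo-3,4-dihydro-2H-chromene-6-carboxylate | COC(=O)c1cc(OC)c2c(c1)[C@@H](c1cc(OC)cc(OC)c1)[C@H](c1ccc(OC)cc1)C(=O)O2
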